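**Strategy.** Locants: ring A (cyclopentane) is C1 (quaternary, CH3), C2, C3, C4 (C–OH, isopropyl), C5 (fusion CH); ring B (cycloheptene) adds C6 (aroyloxy), C7, C8 (CH3), C9, C10 (angeloyloxy). The route rests on cutting C5–C6 and C1–C10 together: the C6 and C10 oxygens are 1,4-related across the C5–C1 fusion bond, the retron of a cleaved cyclobutane-1,2-diol. An enantioselective [2+2] photocycloaddition of 3-methylcyclopent-2-enone with a cyclopentene-1,2-diol bis-silyl ether makes both bonds and quaternary C1 at once from two simple five-membered rings. Glycol cleavage of the 5-4-5 adduct then expands the enediol ring into ring B, the C4 carbonyl serving as handle for the isopropyl carbinol.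

Key step: step 2

Remark 1: α/β denote the faces of the bicyclic core; β is the face of the C5 hydrogen in the target (1-CH3 and 4-OH are α; 4-isopropyl, 6-O and 10-O are β).
Remark 2: 2 is assumed to add anti to its C8 methyl group (8β-CH3 drawn); a C8 epimer would converge at step 9, where C8 becomes sp2.
Remark 3: the (S)-configured Lewis acid of step 2 is assumed to expose the C1 Si face of 3; the antipode from D-proline would serve if the sense were opposite.

Step 1
Reactants: 1 dimethyl 3-methylpentanedioate
Product: 2 4-methyl-1,2-bis(trimethylsilyloxy)cyclopent-1-ene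
Conditions: Na (dispersion), Me3SiCl, toluene, reflux
Reagents that add atoms: chlorotrimethylsilane C[Si](C)(C)Cl
Why: Acyloin condensation with in situ silyl trapping (Rühlmann variant) closes the five-membered ring and captures the enediolate and the methoxide as silyl ethers, suppressing Dieckmann chemistry; 2 is Cs-symmetric.

Step 2
Reactants: 2 4-methyl-1,2-bis(trimethylsilyloxy)cyclopent-1-ene; 3 3-methylcyclopent-2-en-1-one
Product: 4 cis-anti-cis 5-4-5 tricyclic ketone (C4 ketone; 1α-CH3; 5α-H; C6 and C10 OSiMe3; 8β-CH3)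
Conditions: hν (366 nm), AlBr3 adduct of (S)-3,3-bis(3,5-dimethylphenyl)-1-(2,4,6-trifluorophenyl)tetrahydro-1H,3H-pyrrolo[1,2-c][1,3,2]oxazaborole (50 mol%), excess 2, CH2Cl2, −75 °C
Reagents that add atoms: none
Why: Proposed new method: the chiral Lewis acid binds the C4 carbonyl of 3, the red-shifted complex is excited selectively at 366 nm and its triplet adds to the electron-rich tetrasubstituted alkene of 2 through a 1,4-biradical that collapses to the cyclobutane; the closest known reactions are the oxazaborolidine–AlBr3-catalysed enantioselective intermolecular [2+2] photocycloaddition of cyclohex-2-enones with alkenes and the uncatalysed photocycloaddition of cyclopentenones with 1,2-bis(trimethylsilyloxy)cycloalkenes. The four-membered ring (C1, C5, C6, C10) closes by biradical recombination of this intermolecular [2+2] photocycloaddition, forming C5–C6 and C1–C10. The absolute configuration at C1 and C5 should be set by the catalyst, which shields one enone face so that 2 adds to the C1 Si face; the cis fusion of ring A to the cyclobutane is enforced by the five-membered enone, and the C6 and C10 oxygens are necessarily cis on the cyclobutane. The anti arrangement of the two five-membered rings and the 8β-methyl orientation should follow from approach to the less hindered faces. Only enantiofacial selectivity is needed, because 2 is Cs-symmetric and no regiochemistry arises; ground-state Mukaiyama–Michael addition should be suppressed at −75 °C by the β,β-disubstitution of 3.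

Step 3
Reactants: 4 cis-anti-cis 5-4-5 tricyclic ketone
Product: 5 C3=C4 enol triflate
Conditions: KN(SiMe3)2, PhNTf2, THF, −78 °C
Reagents that add atoms: N-phenylbis(trifluoromethanesulfonimide) O=S(=O)(N(c1ccccc1)S(=O)(=O)C(F)(F)F)C(F)(F)F
Why: Kinetic enolate triflation; only C3 can be deprotonated, because enolisation towards C5 would place a double bond at the cyclobutane fusion.

Step 4
Reactants: 5 C3=C4 enol triflate
Product: 6 C3=C4 alkene bearing isopropyl on C4
Conditions: iPrMgCl, Fe(acac)3 (5 mol%), THF/NMP, −30 °C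
Reagents that add atoms: isopropylmagnesium chloride CC(C)[Mg]Cl
Why: Iron-catalysed Kumada-type cross-coupling of an alkenyl triflate with a secondary alkyl Grignard reagent, fast enough at low temperature to spare the tertiary silyl ethers.

Step 5
Reactants: 6 C3=C4 alkene bearing isopropyl on C4
Product: 7 tertiary alcohol (4α-OH; 4β-isopropyl)
Conditions: Mn(dpm)3 (dpm = 2,2,6,6-tetramethylheptane-3,5-dionate, cat.), PhSiH3, O2 (1 atm, saturated solution), iPrOH/CH2Cl2, 0 °C
Reagents that add atoms: dioxygen O=O
Why: Mukaiyama hydration: hydrogen-atom transfer to C3 gives the tertiary C4 radical, which O2 should trap on the convex α face (the concave face is blocked by the cyclobutane and its C6 silyloxy group), placing the hydroxyl cis to the 1-methyl group; O2 saturation is meant to outrun cyclobutylcarbinyl ring opening.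

Step 6
Reactants: 7 tertiary alcohol (4α-OH; 4β-isopropyl)
Product: 10 trans-fused hydroxy diketone (5β-H), via triol 8 (not isolated), via cis-fused diketone 9 (not isolated)
Conditions: K2CO3, MeOH, 0 °C; then NaIO4, H2O, rt; the basic methanol is kept until C5 has equilibrated
Reagents that add atoms: none
Why: Methanolysis of the silyl ethers and Malaprade glycol cleavage of the cis-cyclobutane-1,2-diol expand ring C by the two carbons C1 and C5 to the cycloheptane-1,4-dione; base epimerisation of C5 (α to the C6 ketone) should then favour the trans-fused isomer, which alone allows an O4–H···O=C6 hydrogen bond.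

Step 7
Reactants: 10 trans-fused hydroxy diketone (5β-H)
Product: 11 keto diol (4α-OH; 6β-OH; C10 ketone)
Conditions: Me4NBH(OAc)3, MeCN/AcOH (1:1), −20 °C
Reagents that add atoms: none
Why: Evans–Saksena hydroxyl-directed reduction: the borohydride bound to the α-disposed C4 oxygen delivers hydride intramolecularly to the α face of C6, giving the 6β-alcohol, while the undirected C10 ketone is not reduced by this reagent.

Step 8
Reactants: 11 keto diol (4α-OH; 6β-OH; C10 ketone); 12 4-(tert-butyldimethylsilyloxy)benzoic acid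
Product: 14 6β-aroyloxy ketone, via mixed anhydride 13 (not isolated)
Conditions: 12, 2,4,6-trichlorobenzoyl chloride, Et3N, THF, rt; then 11, 4-(dimethylamino)pyridine, toluene, rt
Reagents that add atoms: none
Why: Yamaguchi esterification acylates the secondary C6 hydroxyl, whereas the tertiary C4 hydroxyl is too hindered to react.

Step 9
Reactants: 14 6β-aroyloxy ketone
Product: 15 C8=C9 enone (C10 ketone)
Conditions: IBX (2-iodoxybenzoic acid), DMSO/fluorobenzene, 70 °C
Reagents that add atoms: none
Why: IBX dehydrogenation of a ketone; C10 can enolise only towards C9 because C1 is quaternary, so the double bond must form at C8=C9, and the C8 stereocentre is erased.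

Step 10
Reactants: 15 C8=C9 enone (C10 ketone)
Product: 16 10β-allylic alcohol
Conditions: (S)-1-methyl-3,3-diphenyltetrahydro-1H,3H-pyrrolo[1,2-c][1,3,2]oxazaborole (20 mol%), catecholborane, toluene, −78 °C
Reagents that add atoms: none
Why: Corey–Bakshi–Shibata 1,2-reduction under reagent control: with the quaternary C1 as the large and the C9 vinyl carbon as the small substituent, the (S)-catalyst should deliver hydride to the α face of C10 and give the (10R), 10β-alcohol.

Step 11
Reactants: 16 10β-allylic alcohol; 17 angelic acid [(Z)-2-methylbut-2-enoic acid]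
Product: 19 10β-angelate silyl ether, via angelic mixed anhydride 18 (not isolated)
Conditions: 17, 2,4,6-trichlorobenzoyl chloride, Et3N, toluene, rt; then 16, 80 °C (no nucleophilic catalyst)
Reagents that add atoms: none
Why: Yamaguchi-type mixed-anhydride acylation of the secondary allylic alcohol; omitting a nucleophilic catalyst avoids the addition–elimination pathway that isomerises angelates to tiglates, so the Z geometry is kept.

Step 12
Reactants: 19 10β-angelate silyl ether
Product: 20 target CNP0273650.2
Conditions: HF·pyridine, pyridine/THF, 0 °C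
Reagents that add atoms: none
Why: Fluoride-mediated cleavage of the aryl silyl ether under buffered conditions that leave both esters, the allylic angelate and the tertiary alcohol untouched.

**Compound list**

1 | dimethyl 3-methylpentanedioate (dimethyl 3-methylglutarate) | COC(=O)CC(C)CC(=O)OC | starting material
2 | 4-methyl-1,2-bis(trimethylsilyloxy)cyclopent-1-ene | CC1CC(O[Si](C)(C)C)=C(O[Si](C)(C)C)C1 | intermediate
3 | 3-methylcyclopent-2-en-1-one | CC1=CC(=O)CC1 | starting material
4 | cis-anti-cis 6,9-dimethyl-1,7-bis(trimethylsilyloxy)tricyclo[5.3.0.0(2,6)]decan-3-one; core locants: C4 ketone, 1α-CH3, 5α-H, cyclobutane C1–C5–C6–C10 on the β face of ring A, OSiMe3 on C6 and C10, 8β-CH3 | O=C1CC[C@]2(C)[C@@]3(O[Si](C)(C)C)C[C@H](C)C[C@@]3(O[Si](C)(C)C)[C@H]12 | intermediate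
5 | C3=C4 enol triflate of 4 (C4–OSO2CF3) | O=S(=O)(OC1=CC[C@]2(C)[C@@]3(O[Si](C)(C)C)C[C@H](C)C[C@@]3(O[Si](C)(C)C)[C@H]12)C(F)(F)F | intermediate
6 | tricyclic C3=C4 alkene with isopropyl on C4, bis(trimethylsilyl) ether | CC(C)C1=CC[C@]2(C)[C@@]3(O[Si](C)(C)C)C[C@H](C)C[C@@]3(O[Si](C)(C)C)[C@H]12 | intermediate
7 | tricyclic tertiary alcohol: 4α-OH, 4β-isopropyl, 1α-CH3, 5α-H, bis(trimethylsilyl) ether | CC(C)[C@]1(O)CC[C@]2(C)[C@@]3(O[Si](C)(C)C)C[C@H](C)C[C@@]3(O[Si](C)(C)C)[C@H]12 | intermediate
8 | tricyclic 4α,6,10-triol (cyclobutane-1,2-diol) | CC(C)[C@]1(O)CC[C@]2(C)[C@@]3(O)C[C@H](C)C[C@@]3(O)[C@H]12 | intermediate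
9 | cis-fused bicyclo[5.3.0]decane hydroxy diketone: C6 and C10 ketones, 4α-OH, 4β-isopropyl, 1α-CH3, 5α-H, 8β-CH3 | CC(C)[C@]1(O)CC[C@]2(C)C(=O)C[C@H](C)CC(=O)[C@H]12 | intermediate
10 | trans-fused hydroxy diketone: as 9 but 5β-H | CC(C)[C@]1(O)CC[C@]2(C)C(=O)C[C@H](C)CC(=O)[C@@H]12 | intermediate
11 | trans-fused keto diol: 4α-OH, 6β-OH, C10 ketone, 8β-CH3 | O=C1C[C@H](C)C[C@H](O)[C@@H]2[C@]1(C)CC[C@@]2(O)C(C)C | intermediate
12 | 4-(tert-butyldimethylsilyloxy)benzoic acid | CC(C)(C)[Si](C)(C)Oc1ccc(cc1)C(=O)O | starting material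
13 | 4-(tert-butyldimethylsilyloxy)benzoic 2,4,6-trichlorobenzoic anhydride | CC(C)(C)[Si](C)(C)Oc1ccc(cc1)C(=O)OC(=O)c1c(Cl)cc(Cl)cc1Cl | intermediate
14 | 6β-[4-(tert-butyldimethylsilyloxy)benzoyloxy]-4α-hydroxy ketone (C10 ketone, 8β-CH3) | O=C1C[C@H](C)C[C@H](OC(=O)c2ccc(O[Si](C)(C)C(C)(C)C)cc2)[C@@H]2[C@]1(C)CC[C@@]2(O)C(C)C | intermediate
15 | C8=C9 enone (C10 ketone) with 6β-aroyloxy and 4α-OH | O=C1C=C(C)C[C@H](OC(=O)c2ccc(O[Si](C)(C)C(C)(C)C)cc2)[C@@H]2[C@]1(C)CC[C@@]2(O)C(C)C | intermediate
16 | 10β-allylic alcohol with 6β-aroyloxy and 4α-OH | O[C@@H]1C=C(C)C[C@H](OC(=O)c2ccc(O[Si](C)(C)C(C)(C)C)cc2)[C@@H]2[C@]1(C)CC[C@@]2(O)C(C)C | intermediate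
17 | angelic acid, (Z)-2-methylbut-2-enoic acid | C/C=C(/C)C(=O)O | starting material
18 | angelic 2,4,6-trichlorobenzoic anhydride | C/C=C(/C)C(=O)OC(=O)c1c(Cl)cc(Cl)cc1Cl | intermediate
19 | 10β-angelate, 6β-[4-(tert-butyldimethylsilyloxy)benzoate], 4α-OH | C/C=C(/C)C(=O)O[C@@H]1C=C(C)C[C@H](OC(=O)c2ccc(O[Si](C)(C)C(C)(C)C)cc2)[C@@H]2[C@]1(C)CC[C@@]2(O)C(C)C | intermediate
20 | CNP0273650.2: 10β-angeloyloxy-6β-(4-hydroxybenzoyloxy)-4α-hydroxy-4β-isopropyl-1α,8-dimethyl trans-fused bicyclo[5.3.0]dec-8-ene (core locants) | C/C=C(/C)C(=O)O[C@@H]1C=C(C)C[C@H](OC(=O)c2ccc(O)cc2)[C@@H]2[C@]1(C)CC[C@@]2(O)C(C)C | target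

**Step count.** Total: 12 steps. Longest linear sequence: 12 steps (1 → 20).

**Three steps most likely to fail**

1. Step 2 (Proposed new method). What may go wrong: enantiofacial discrimination on the five-membered, β-substituted enone may be insufficient, or Lewis acid-induced silyl transfer and ground-state Mukaiyama–Michael addition may consume 2 before excitation. Fallback from 3 (with 2) back to 4: irradiation of 3 with excess 2 at 350 nm through Pyrex in hexane without any Lewis acid, the established uncatalysed enone–enediol bis-silyl ether photocycloaddition, should give the racemate, that is 4 together with its mirror image, the enantiomeric photoadduct F1. Preparative HPLC on a cellulose tris(3,5-dimethylphenylcarbamate) stationary phase should then deliver 4.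

2. Step 10. What may go wrong: substrate-controlled hydride delivery anti to the axial 1α-methyl group may override reagent control and give the 10α-epimer. Fallback from 14 back to 16: oxygen instead of hydrogen is delivered to C10.
 - Ketone 14 would be converted (KN(SiMe3)2, PhNTf2, THF, −78 °C) into the C9=C10 enol triflate F2.
 - Formate reduction (Pd(OAc)2, PPh3, HCO2H, Bu3N, DMF, 60 °C) should turn F2 into the C9=C10 alkene F3.
 - Epoxidation with mCPBA anti to the 1α-methyl group should give the 9β,10β-epoxide F4.
 - Opening at the less hindered C9 with PhSeNa [(PhSe)2, NaBH4, EtOH] would give the 9α-phenylselanyl 10β-alcohol F5.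
 - H2O2 oxidation and syn-elimination of the selenoxide towards the 8α-hydrogen, away from the carbinol carbon, would return 16.
 - This fallback serves only the 8β-methyl epimer drawn.

3. Step 6. What may go wrong: retro-aldol opening of the tertiary β-hydroxy ketone may compete with the C5 epimerisation, and the position of the cis/trans equilibrium is not known in advance. Fallback from 7 back to 10: the tertiary hydroxyl is masked before the base step.
 - Et3SiOTf and 2,6-lutidine (CH2Cl2, −78 °C) should give the C4 triethylsilyl ether F6.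
 - K2CO3/MeOH should remove only the two trimethylsilyl groups, NaIO4 should cleave the diol, and DBU in toluene should equilibrate C5 without a free alkoxide, giving the trans-fused silyl ether diketone F7.
 - HF·pyridine would then liberate 10.

Further compounds
F1 | step 2 | enantiomer of photoadduct 4 | O=C1CC[C@@]2(C)[C@]3(O[Si](C)(C)C)C[C@@H](C)C[C@]3(O[Si](C)(C)C)[C@@H]12
F2 | step 10 | C9=C10 enol triflate of 14 | O=S(=O)(OC1=C[C@H](C)C[C@H](OC(=O)c2ccc(O[Si](C)(C)C(C)(C)C)cc2)[C@@H]2[C@]1(C)CC[C@@]2(O)C(C)C)C(F)(F)F
F3 | step 10 | C9=C10 alkene (8β-CH3, 6β-aroyloxy, 4α-OH) | C1=C[C@H](C)C[C@H](OC(=O)c2ccc(O[Si](C)(C)C(C)(C)C)cc2)[C@@H]2[C@]1(C)CC[C@@]2(O)C(C)C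
F4 | step 10 | 9β,10β-epoxide | [C@@H]1(O3)[C@H]3[C@H](C)C[C@H](OC(=O)c4ccc(O[Si](C)(C)C(C)(C)C)cc4)[C@@H]2[C@]1(C)CC[C@@]2(O)C(C)C
F5 | step 10 | 9α-phenylselanyl 10β-alcohol | O[C@@H]1[C@@H]([Se]c3ccccc3)[C@H](C)C[C@H](OC(=O)c4ccc(O[Si](C)(C)C(C)(C)C)cc4)[C@@H]2[C@]1(C)CC[C@@]2(O)C(C)C
F6 | step 6 | C4 triethylsilyl ether of 7 | CC(C)[C@]1(O[Si](CC)(CC)CC)CC[C@]2(C)[C@@]3(O[Si](C)(C)C)C[C@H](C)C[C@@]3(O[Si](C)(C)C)[C@H]12
F7 | step 6 | trans-fused diketone, C4 triethylsilyl ether | O=C1C[C@H](C)CC(=O)[C@@H]2[C@]1(C)CC[C@@]2(O[Si](CC)(CC)CC)C(C)C
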